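**Assumption:** 9, 11 and 12 are taken as purchasable arenes; each is a simply halogenated or oxygenated benzene, and nothing in the route depends on how they are made.

## Structural features

The target (C30H22O15) is a linear pentamer of phloroglucinol. Five benzene rings A to E are held together by four diaryl ether bridges, A5–O–B1, B6–O–C1, C4–O–D1 and D6–O–E1. It carries eleven free phenolic hydroxyls and no stereocentre, so no stereocentres have to be related to each other. In every bridge the oxygen belongs to the 1,3,5-oxygen set of one ring and is bonded to a carbon of the next ring that lies between two oxygen-bearing carbons (B1 between B2 and B6, C1 between C2 and C6, D1 between D2 and D6, E1 between E2 and E6). Ring A is therefore 1,3,5-trioxygenated and rings B to E are 1,2,3,5-tetraoxygenated; rings B and D are bridged through adjacent carbons and ring C through para carbons. The free polyphenol is electron-rich, polar and sensitive to air, above all under base, so the hydroxyls must travel masked and be released last; the diaryl ethers themselves are robust. The real difficulty is steric and regiochemical: each ether carbon is flanked by two oxygen substituents, a hindered and electron-rich site that resists ordinary aryl ether coupling, and on rings B and D one of three similar oxygens has to be singled out. The key step exploits the fact that the A5 oxygen is bonded to B1, the carbon ortho to the B6 oxygen. This is the connectivity formed when a phenol oxygen adds to the ortho carbon of an oxidised phenol, and the oxidised phenol's own oxygen emerges as the only free hydroxyl, B6–OH, exactly where ring C has to be attached.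

## Logic of the disconnections

**19 to 18.** Ten O–CH3 bonds are cut. The free polyphenol cannot be carried through base, copper or peracid, and methyl is the smallest mask that survives all of these. The gain is a stable, chromatographable precursor. The demand is one final cleavage of ten alkyl aryl ethers that leaves the four diaryl ethers intact.

**18 to 16 (through 17).** The C2–O bond of ring C is exchanged for a C2–CHO bond. The formyl group is what activates the neighbouring C1 for substitution, and its oxidative replacement by oxygen gives a hydroxyl that the target wants free anyway. The gain is that no protecting group is spent on this oxygen. The demand is aryl migration rather than hydride migration in the peracid step, and no attack of the peracid on the other electron-rich rings.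

**16 to 10 and 15.** The C4–O bond of the C4–O–D1 bridge is cut, the oxygen staying on D1. C4 is the only ether carbon of the molecule with two hydrogen neighbours, so the hindered partner can be the nucleophile and the unhindered one the halide. The gain is the division of the pentamer into a trimer and a dimer. The demand is a copper coupling that accepts a di-ortho-substituted phenoxide and tolerates an aldehyde.

**15 to 13 (through 14), then 13 to 11 and 12.** D1–OH is traced to D1–CHO, and the D6–O bond is cut with the oxygen staying on E1. The formyl group activates the ortho fluoride for substitution and then becomes the hydroxyl. The gain is two purchasable single rings. The demand is substitution by a phenoxide that has two ortho substituents.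

**10 to 8 and 9.** The C1–O bond of the B6–O–C1 bridge is cut, the oxygen staying on B6. B6–OH is the only free hydroxyl of 8, and C1 of 9 carries fluoride next to the formyl group. The gain is a trimer from a dimer and one ring, with bromine at C4 in reserve for the next bridge. The demand is substitution at a fluoride flanked on both sides without loss of the bromide.

**8 to 6 (through 7).** Three C–Br bonds and two C–CO2CH2Ph bonds are added back. These blocking groups are what the oxidative coupling needs. The ester is taken as benzyl rather than methyl, because a methyl ester between two methoxy groups would need forcing saponification, whereas benzyl leaves in the same hydrogenolysis that removes the bromines. The gain is a single deblocking step. The demand is that the liberated 2,4,6-trioxygenated acids lose CO2 readily, which they should.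

**6 to 5, then 5 to two molecules of 4.** The A5–O–B1 bond is cut at O–B1; 5 is the direct product of coupling and 6 its reduced, aromatic form. The cut follows the oxygen-to-ortho-carbon pattern of phenol oxidation. The gain is a dimer from one monomer used twice, with B6–OH differentiated by the reaction itself. The demand is O–C rather than C–C coupling, at the ortho rather than the para carbon.

**4 to 3 to 2 to 1.** The benzyl ester C–O bond, the carboxylic oxidation level and two C–Br bonds are removed in turn. Bromination is placed first so that the ring is blocked before the chlorite oxidation. The gain is a commercial aldehyde. The demand is esterification of the acid without alkylation of the acidic bromophenol.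

## Other disconnections considered

**Alternative 1:** The cut is the C–C bond A2–A3, so that ring A is grown on the A5 oxygen instead of being brought in as an arene.

- Forward key step: the hindered B1 hydroxyl of the nonamethyl tetramer phenol A4 would be joined by addition–elimination to C4 of an activated form (4-sulfonate or 4-halide) of triacetic acid lactone A5, giving the 4-aryloxy-6-methyl-2-pyrone A2. Mg(OMe)2 would open the lactone to the methyl 3-aryloxy-5-oxohex-2-enoate A3. The magnesium-bound enolate of its methyl ketone would close on the ester (Claisen-type acylation) and aromatise to the resorcinol A1.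
- Correction of a descriptor: the enoate that keeps the ring geometry and can close has the ester carbon and the methylene group cis. Because aryloxy outranks methylene, this is (2E), not (2Z), and A3 is drawn so.
- In its favour: the A–B ether is made with the hindered oxygen as nucleophile on a vinylogous acyl electrophile, which is easier than any aryl–oxygen coupling. Ring A needs no bromine or ester blocking groups and arrives with both hydroxyls free, so two fewer methyl ethers have to be cleaved. On these points it is the better plan.
- Against it here: it presupposes A4, that is rings B to E with all three difficult ethers in place and with B1–OH singled out, so the hard part of the problem is only postponed. The condensation would be run on the most valuable intermediate. Methoxide could also add to the aryloxy-bearing carbon of A2 or A3 and expel the aryloxide, which is a better leaving group than the alkoxides for which this ring synthesis is established.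
- Comparison: both plans address the same junction. The alternative builds one ring and one C–C bond; the chosen step builds one C–O bond and no ring. An ionic, templated condensation stands against an electron-transfer coupling, and neither raises a stereochemical question. The alternative spends two steps after A4 where the chosen plan spends three after 4, which is about equal. The chosen plan, however, makes its ether first, on a cheap monomer, and leaves B6–OH as the handle for the next bond, whereas the alternative gives no help in assembling A4.

**Alternative 2:** The cuts are the C–C bonds C2–C3 and C5–C6, which divide ring C into a three-carbon unit carrying the B6 oxygen and a three-carbon unit carrying the D1 oxygen.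

- Forward key step: the aryloxymalonyl dichloride A7 (from 8 by O-alkylation with a halomalonate, saponification and chlorination) would doubly C-acylate the dienolate of the 3-aryloxyglutaconate A8 (from 15 and a 3-chloroglutaconate). The cyclic trione would tautomerise to the diester A6. Hydrolysis, decarboxylation and demethylation would follow.
- In its favour: it is the most convergent plan, a union of the two dimers that the chosen route also prepares. Both ether bonds to ring C are made as alkyl or vinyl ethers before that ring exists, so no aryl–oxygen bond has to be forged at a carbon between two oxygens. Here it is better than the chosen plan, which needs a substitution and a copper coupling for the same two bonds.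
- Against it here: A7 places an acid chloride two atoms from ring B, whose B5 carbon is ortho to the ether oxygen and para to a methoxy group. Intramolecular Friedel–Crafts acylation to a benzofuranone is therefore expected to compete as soon as the chloride or its ketene forms. Malonyl dichlorides also tend to O-acylate enolates and end as hydroxypyranones. A6 carries two esters between oxygens, whose hydrolysis is slow even though the decarboxylation is easy.
- Comparison: the alternative builds one ring and two C–C bonds and settles the B–C and C–D junctions at once. It does not address the A–B ether and still relies on a dimer such as 8, so it competes with steps 7, 10 and 11 and not with the key step. Its selectivity question is C- against O-acylation; that of the chosen key step is O- against C-coupling. It needs about seven operations from 8 and 15 to the target against four in the chosen route, so the chosen route is shorter, while the alternative is the more convergent.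

**Alternative 3:** The cut is the C–C bond D3–D4, ring D being unfolded to a four-membered ring.

- Forward key step: addition–elimination of 11 to a squarate-derived ester would give the cyclobutenedione A11. 1-Ethoxyvinyllithium A12 would add to the carbonyl next to the aryloxy carbon to give the carbinol A10 (racemic). On heating, A10 would open by a 4-electron electrocyclic process with the hydroxyl turning outward to the dienylketene A13. Its 6-electron electrocyclisation and tautomerisation would give the hydroquinone A9 (Moore rearrangement).
- In its favour: the D–E ether is made on a strained vinylogous ester. The thermal cascade needs no reagent and fixes the four oxygens of ring D with no regiochemical choice, leaving D1–OH free for the bond to ring C. In regiocontrol it is the equal of the substitution/Dakin pair chosen here, and it is better in using no oxidant.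
- Against it here: A9 has two free hydroxyls, and the less hindered D4–OH must be capped before D1–OH can be coupled. The hydroquinone is prone to air oxidation. Making A12 requires an alkyllithium metalation of ethyl vinyl ether at low temperature, the least safe operation of any plan considered. D2 arrives as an ethyl ether, which is no better and no worse than methyl for the final cleavage.
- Comparison: it builds one ring and one C–C bond for a peripheral dimer and leaves the A–B, B–C and C–D junctions to other chemistry, so it could replace only steps 8 and 9. A concerted thermal cascade stands against an ionic substitution–oxidation pair. It needs about five steps to a usable D–E phenol against two, so the chosen route is clearly shorter.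

Key step: step 4

## Route

**Step 1**
Reactants: 1 4-hydroxy-2,6-dimethoxybenzaldehyde
Product: 2 3,5-dibromo-4-hydroxy-2,6-dimethoxybenzaldehyde
Conditions: NBS (2.05 equiv), MeCN, 0 °C to rt
Reagents that add atoms: N-bromosuccinimide, O=C1CCC(=O)N1Br
Why: Electrophilic aromatic bromination; the two open positions are ortho to the hydroxyl and activated by both methoxy groups, so two equivalents should stop at the 3,5-dibromide. Blocking the ring first also shields it from chlorination in step 2, and NBS avoids handling liquid bromine.

**Step 2**
Reactants: 2 3,5-dibromo-4-hydroxy-2,6-dimethoxybenzaldehyde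
Product: 3 3,5-dibromo-4-hydroxy-2,6-dimethoxybenzoic acid
Conditions: NaClO2, NaH2PO4, 2-methylbut-2-ene, tBuOH–H2O, rt
Reagents that add atoms: sodium chlorite, [Na+].[O-]Cl=O
Why: Pinnick oxidation; chlorous acid oxidises the non-enolisable aldehyde and the alkene traps hypochlorous acid, while the fully substituted, bromine-deactivated ring offers no site for chlorination.

**Step 3**
Reactants: 3 3,5-dibromo-4-hydroxy-2,6-dimethoxybenzoic acid
Product: 4 benzyl 3,5-dibromo-4-hydroxy-2,6-dimethoxybenzoate
Conditions: BnBr (1.05 equiv), KHCO3 (1.0 equiv), DMF, rt
Reagents that add atoms: benzyl bromide, BrCc1ccccc1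
Why: SN2 O-alkylation of a carboxylate; one equivalent of hydrogencarbonate ionises the carboxylic acid ahead of the less acidic, doubly ortho-hindered bromophenol, so the ester should form with the phenol left free. Benzyl is chosen so that step 6 can remove the ester together with the bromines.

**Step 4**
Reactants: 4 benzyl 3,5-dibromo-4-hydroxy-2,6-dimethoxybenzoate (two molecules)
Product: 5 benzyl 3,5-dibromo-3-{2,6-dibromo-4-[(benzyloxy)carbonyl]-3,5-dimethoxyphenoxy}-2,6-dimethoxy-4-oxocyclohexa-1,5-diene-1-carboxylate (racemic)
Conditions: anodic oxidation, divided cell, graphite anode, Pt cathode, constant current (about 1 F per mol of 4), nBu4NBF4 (0.1 M), 2,6-lutidine (1 equiv), MeCN, 0 °C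
Reagents that add atoms: none
Why: Lutidine-assisted two-electron oxidation of 4 at the carbon anode gives a phenoxonium ion (equivalently, a pair of phenoxyl radicals), and the phenol oxygen of a second molecule of 4 bonds to a bromine-bearing ortho carbon, so that the O–B1 bond forms and the attacked ring is left as the 6-aryloxy-6-bromocyclohexa-2,4-dienone 5. The closest known reaction type is the anodic oxidation of 2,6-dihalophenols to aryloxy dienone dimers that zinc reduces to ortho-hydroxy diaryl ethers; the methoxy and ester groups are added spectators. No ring is closed. One stereocentre is created, the quaternary carbon bearing bromine and aryloxy; nothing controls it, 5 is racemic, and step 5 removes it. The step needs O–C rather than C–C coupling, ortho rather than para attack, and a stop at the dimer. Every ring carbon of 4 is substituted, so a C–C adduct could not rearomatise and would join two quaternary carbons; the para carbon bears the electron-withdrawing ester, which cannot leave, while each ortho carbon is stabilised by both methoxy groups and bears bromide, the group that departs in step 5. Product 5 has no free hydroxyl and should be harder to oxidise than 4, the charge is limited to about one faraday per mole of 4, and the divided cell keeps the reducible dienone away from the cathode. A tetrafluoroborate electrolyte is used in place of a perchlorate for safety.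

**Step 5**
Reactants: 5 benzyl 3,5-dibromo-3-{2,6-dibromo-4-[(benzyloxy)carbonyl]-3,5-dimethoxyphenoxy}-2,6-dimethoxy-4-oxocyclohexa-1,5-diene-1-carboxylate
Product: 6 benzyl 5-bromo-3-{2,6-dibromo-4-[(benzyloxy)carbonyl]-3,5-dimethoxyphenoxy}-4-hydroxy-2,6-dimethoxybenzoate
Conditions: Zn dust, AcOH–THF, 0 °C to rt
Reagents that add atoms: none
Why: Reductive dehalogenation of an alpha-bromo dienone by zinc; two-electron transfer expels bromide from the quaternary carbon and the ring aromatises to the phenol, which erases the stereocentre. Aryl bromides and benzyl esters are inert to zinc in acetic acid.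

**Step 6**
Reactants: 6 benzyl 5-bromo-3-{2,6-dibromo-4-[(benzyloxy)carbonyl]-3,5-dimethoxyphenoxy}-4-hydroxy-2,6-dimethoxybenzoate
Product: 8 2-(3,5-dimethoxyphenoxy)-3,5-dimethoxyphenol, via diacid 7 (not isolated)
Conditions: H2 (1–3 atm), 10% Pd/C, NaOAc, MeOH–EtOAc, rt; filter; then 2 M aq. HCl, dioxane, 90 °C
Reagents that add atoms: none
Why: Catalytic hydrogenolysis cleaves the three aryl C–Br bonds and both benzyl esters in one operation. The two 2,4,6-trioxygenated benzoic acids of 7 then undergo acid-promoted protodecarboxylation through ipso protonation on warming.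

**Step 7**
Reactants: 8 2-(3,5-dimethoxyphenoxy)-3,5-dimethoxyphenol; 9 5-bromo-2-fluoro-3-methoxybenzaldehyde
Product: 10 5-bromo-2-[2-(3,5-dimethoxyphenoxy)-3,5-dimethoxyphenoxy]-3-methoxybenzaldehyde
Conditions: K2CO3, DMF, 100 °C
Reagents that add atoms: none
Why: Nucleophilic aromatic substitution (SNAr) through a Meisenheimer adduct; the fluoride is activated by the ortho formyl group and the para bromine, and the phenoxide of 8 has only one ortho substituent. Without a metal catalyst the aryl bromide is untouched.

**Step 8**
Reactants: 11 2,4,6-trimethoxyphenol; 12 2-fluoro-4,6-dimethoxybenzaldehyde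
Product: 13 2,4-dimethoxy-6-(2,4,6-trimethoxyphenoxy)benzaldehyde
Conditions: K2CO3, DMSO, 110 °C, under N2
Reagents that add atoms: none
Why: SNAr; fluoride ortho to the formyl group is displaced by the electron-rich phenoxide, and the two methoxy groups of 12 are meta to the reacting carbon, so they do not place charge against the Meisenheimer adduct.

**Step 9**
Reactants: 13 2,4-dimethoxy-6-(2,4,6-trimethoxyphenoxy)benzaldehyde
Product: 15 2,4-dimethoxy-6-(2,4,6-trimethoxyphenoxy)phenol, via aryl formate 14 (not isolated)
Conditions: mCPBA, CH2Cl2, 0 °C to rt; aq. NaHCO3 wash; then K2CO3 (cat.), MeOH, rt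
Reagents that add atoms: 3-chloroperoxybenzoic acid, OOC(=O)c1cccc(Cl)c1
Why: Dakin-type Baeyer–Villiger oxidation; the 2,4,6-trioxygenated aryl group migrates in preference to hydride, and methanolysis of the formate frees the hindered D1 hydroxyl.

**Step 10**
Reactants: 10 5-bromo-2-[2-(3,5-dimethoxyphenoxy)-3,5-dimethoxyphenoxy]-3-methoxybenzaldehyde; 15 2,4-dimethoxy-6-(2,4,6-trimethoxyphenoxy)phenol
Product: 16 2-[2-(3,5-dimethoxyphenoxy)-3,5-dimethoxyphenoxy]-5-[2,4-dimethoxy-6-(2,4,6-trimethoxyphenoxy)phenoxy]-3-methoxybenzaldehyde
Conditions: CuI (10 mol%), picolinic acid (20 mol%), K3PO4, DMSO, 90 °C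
Reagents that add atoms: none
Why: Ullmann-type diaryl ether coupling catalysed by monovalent copper; the bromide has two hydrogen neighbours, so the hindered phenoxide of 15 can be accommodated, and the picolinate ligand is suited to di-ortho-substituted phenols.

**Step 11**
Reactants: 16 2-[2-(3,5-dimethoxyphenoxy)-3,5-dimethoxyphenoxy]-5-[2,4-dimethoxy-6-(2,4,6-trimethoxyphenoxy)phenoxy]-3-methoxybenzaldehyde
Product: 18 2-[2-(3,5-dimethoxyphenoxy)-3,5-dimethoxyphenoxy]-5-[2,4-dimethoxy-6-(2,4,6-trimethoxyphenoxy)phenoxy]-3-methoxyphenol, via aryl formate 17 (not isolated)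
Conditions: mCPBA (1.2 equiv), CH2Cl2, 0 °C; aq. NaHCO3 wash; then K2CO3 (cat.), MeOH, rt
Reagents that add atoms: 3-chloroperoxybenzoic acid, OOC(=O)c1cccc(Cl)c1
Why: Dakin-type Baeyer–Villiger oxidation; the aryl group bearing an ortho aryloxy donor migrates, as in the established conversion of 2-aryloxybenzaldehydes to 2-aryloxyphenols. The hydroxyl set free is C2–OH of ring C, which the target has unprotected.

**Step 12**
Reactants: 18 2-[2-(3,5-dimethoxyphenoxy)-3,5-dimethoxyphenoxy]-5-[2,4-dimethoxy-6-(2,4,6-trimethoxyphenoxy)phenoxy]-3-methoxyphenol
Product: 19 2-[2-(3,5-dihydroxyphenoxy)-3,5-dihydroxyphenoxy]-5-[2,4-dihydroxy-6-(2,4,6-trihydroxyphenoxy)phenoxy]benzene-1,3-diol (target)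
Conditions: BBr3 (excess), CH2Cl2, −78 °C to rt; then MeOH, H2O; work-up under argon
Reagents that add atoms: none
Why: Lewis-acid cleavage of alkyl aryl ethers; BBr3 binds each methoxy oxygen and bromide removes the methyl group by SN2, while the diaryl ether bridges offer no sp3 carbon and should survive.

## Compound list

1 | 4-hydroxy-2,6-dimethoxybenzaldehyde | COc1cc(O)cc(OC)c1C=O | starting material
2 | 3,5-dibromo-4-hydroxy-2,6-dimethoxybenzaldehyde | O=Cc1c(OC)c(Br)c(O)c(Br)c1OC | intermediate
3 | 3,5-dibromo-4-hydroxy-2,6-dimethoxybenzoic acid | OC(=O)c1c(OC)c(Br)c(O)c(Br)c1OC | intermediate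
4 | benzyl 3,5-dibromo-4-hydroxy-2,6-dimethoxybenzoate (key-step precursor) | O=C(OCc1ccccc1)c1c(OC)c(Br)c(O)c(Br)c1OC | intermediate
5 | benzyl 3,5-dibromo-3-{2,6-dibromo-4-[(benzyloxy)carbonyl]-3,5-dimethoxyphenoxy}-2,6-dimethoxy-4-oxocyclohexa-1,5-diene-1-carboxylate, racemic (key-step product) | O=C(OCc1ccccc1)C1=C(OC)C(Br)(Oc2c(Br)c(OC)c(C(=O)OCc3ccccc3)c(OC)c2Br)C(=O)C(Br)=C1OC | intermediate
6 | benzyl 5-bromo-3-{2,6-dibromo-4-[(benzyloxy)carbonyl]-3,5-dimethoxyphenoxy}-4-hydroxy-2,6-dimethoxybenzoate | O=C(OCc1ccccc1)c1c(OC)c(Oc2c(Br)c(OC)c(C(=O)OCc3ccccc3)c(OC)c2Br)c(O)c(Br)c1OC | intermediate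
7 | 3-(4-carboxy-3,5-dimethoxyphenoxy)-4-hydroxy-2,6-dimethoxybenzoic acid (not isolated) | COc1cc(Oc2c(O)cc(OC)c(C(=O)O)c2OC)cc(OC)c1C(=O)O | intermediate
8 | 2-(3,5-dimethoxyphenoxy)-3,5-dimethoxyphenol | COc1cc(OC)cc(Oc2c(O)cc(OC)cc2OC)c1 | intermediate
9 | 5-bromo-2-fluoro-3-methoxybenzaldehyde | COc1cc(Br)cc(C=O)c1F | starting material
10 | 5-bromo-2-[2-(3,5-dimethoxyphenoxy)-3,5-dimethoxyphenoxy]-3-methoxybenzaldehyde | COc1cc(Br)cc(C=O)c1Oc1cc(OC)cc(OC)c1Oc1cc(OC)cc(OC)c1 | intermediate
11 | 2,4,6-trimethoxyphenol | COc1cc(OC)c(O)c(OC)c1 | starting material
12 | 2-fluoro-4,6-dimethoxybenzaldehyde | COc1cc(F)c(C=O)c(OC)c1 | starting material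
13 | 2,4-dimethoxy-6-(2,4,6-trimethoxyphenoxy)benzaldehyde | COc1cc(OC)c(C=O)c(Oc2c(OC)cc(OC)cc2OC)c1 | intermediate
14 | 2,4-dimethoxy-6-(2,4,6-trimethoxyphenoxy)phenyl formate (not isolated) | COc1cc(OC)c(OC=O)c(Oc2c(OC)cc(OC)cc2OC)c1 | intermediate
15 | 2,4-dimethoxy-6-(2,4,6-trimethoxyphenoxy)phenol | COc1cc(OC)c(O)c(Oc2c(OC)cc(OC)cc2OC)c1 | intermediate
16 | 2-[2-(3,5-dimethoxyphenoxy)-3,5-dimethoxyphenoxy]-5-[2,4-dimethoxy-6-(2,4,6-trimethoxyphenoxy)phenoxy]-3-methoxybenzaldehyde | COc1cc(Oc2c(OC)cc(OC)cc2Oc2c(OC)cc(OC)cc2OC)cc(C=O)c1Oc1cc(OC)cc(OC)c1Oc1cc(OC)cc(OC)c1 | intermediate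
17 | 2-[2-(3,5-dimethoxyphenoxy)-3,5-dimethoxyphenoxy]-5-[2,4-dimethoxy-6-(2,4,6-trimethoxyphenoxy)phenoxy]-3-methoxyphenyl formate (not isolated) | COc1cc(Oc2c(OC)cc(OC)cc2Oc2c(OC)cc(OC)cc2OC)cc(OC=O)c1Oc1cc(OC)cc(OC)c1Oc1cc(OC)cc(OC)c1 | intermediate
18 | 2-[2-(3,5-dimethoxyphenoxy)-3,5-dimethoxyphenoxy]-5-[2,4-dimethoxy-6-(2,4,6-trimethoxyphenoxy)phenoxy]-3-methoxyphenol | COc1cc(Oc2c(OC)cc(OC)cc2Oc2c(OC)cc(OC)cc2OC)cc(O)c1Oc1cc(OC)cc(OC)c1Oc1cc(OC)cc(OC)c1 | intermediate
19 | 2-[2-(3,5-dihydroxyphenoxy)-3,5-dihydroxyphenoxy]-5-[2,4-dihydroxy-6-(2,4,6-trihydroxyphenoxy)phenoxy]benzene-1,3-diol | Oc1cc(O)cc(Oc2c(O)cc(O)cc2Oc2c(O)cc(Oc3c(O)cc(O)cc3Oc3c(O)cc(O)cc3O)cc2O)c1 | target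

## Step count and least certain steps

Total: 12 steps. Longest linear sequence: 10 steps (steps 1 to 7, 10, 11 and 12); the D–E branch (steps 8 and 9) joins at step 10.

**Step 4 (key step).** The phenoxide of 4 is flanked by two bromines and is a weak nucleophile. The oxidised species may therefore be captured by adventitious water or at the para carbon instead, and the dienone may be consumed by further electron transfer if the potential drifts. The fallback gives up the oxidative coupling and makes the same ether by substitution. It sets out from 9. SNAr with 3,5-dimethoxyphenol F1 (K2CO3, DMF, 100 °C) should give 5-bromo-2-(3,5-dimethoxyphenoxy)-3-methoxybenzaldehyde F2. Dakin oxidation (mCPBA, then K2CO3 in MeOH) would pass through 5-bromo-2-(3,5-dimethoxyphenoxy)-3-methoxyphenyl formate F3 to 5-bromo-2-(3,5-dimethoxyphenoxy)-3-methoxyphenol F4. Ullmann-type methoxylation of the bromide (NaOMe, CuI, DMF–MeOH, 110 °C) then comes back to the route at 8.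

**Step 7.** Addition to a fluoride flanked on both sides may be slow, and at the temperature then required the formyl group may be degraded by base through disproportionation or condensation. The fallback runs the substitution on a nitrile, which tolerates stronger base and heat, and adjusts the oxidation level afterwards. It sets out from 8. Reaction with 5-bromo-2-fluoro-3-methoxybenzonitrile F5 (Cs2CO3, DMSO, 130 °C) should give 5-bromo-2-[2-(3,5-dimethoxyphenoxy)-3,5-dimethoxyphenoxy]-3-methoxybenzonitrile F6. Reduction with diisobutylaluminium hydride iBu2AlH (toluene, −78 °C) and hydrolysis of the aldimine F7 with dilute HCl comes back to the route at 10.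

**Step 8.** The very electron-rich phenoxide of 11 may be oxidatively degraded before it displaces fluoride from an aldehyde whose acceptor strength is lowered by two methoxy donors. The fallback replaces the substitution by a copper-catalysed coupling of an ortho-formyl aryl bromide, an activated Ullmann partner. It sets out from 11, which is coupled with 2-bromo-4,6-dimethoxybenzaldehyde F8 (CuI, picolinic acid, K3PO4, DMSO, 80 °C), and comes back to the route at 13.

**Step 10.** Copper turnover with a di-ortho-substituted phenoxide and an electron-rich bromide may be slow. That leaves time for hydrodebromination and for the phenoxide to exchange the formyl-activated B–O–C ether. The fallback changes the order of bond formation so that the copper coupling is done on a single ring with the aldehyde masked. It sets out from 9, which is converted (ethylene glycol, TsOH, toluene, reflux) into 2-(5-bromo-2-fluoro-3-methoxyphenyl)-1,3-dioxolane F9. Coupling with 15 under the conditions of step 10, the unactivated fluoride being inert, should give 2-{5-[2,4-dimethoxy-6-(2,4,6-trimethoxyphenoxy)phenoxy]-2-fluoro-3-methoxyphenyl}-1,3-dioxolane F10. Aqueous HCl in THF releases 5-[2,4-dimethoxy-6-(2,4,6-trimethoxyphenoxy)phenoxy]-2-fluoro-3-methoxybenzaldehyde F11. SNAr of F11 with 8 (Cs2CO3, DMSO, 120 °C) comes back to the route at 16.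

**Step 12.** Some of the ten methyl ethers may be cleaved incompletely, and the free polyphenol may be lost by air oxidation during isolation. The fallback does not isolate the free phenol directly. It sets out from 18. After the BBr3 treatment and evaporation, the crude product is peracetylated (Ac2O, pyridine) to the undecaacetate F12, which is stable and can be purified on silica. Acid methanolysis (HCl in MeOH, rt, under argon) then comes back to the route at 19.

## Further compounds

F1 | step 4 | 3,5-dimethoxyphenol | COc1cc(O)cc(OC)c1
F2 | step 4 | 5-bromo-2-(3,5-dimethoxyphenoxy)-3-methoxybenzaldehyde | COc1cc(Br)cc(C=O)c1Oc1cc(OC)cc(OC)c1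
F3 | step 4 | 5-bromo-2-(3,5-dimethoxyphenoxy)-3-methoxyphenyl formate | COc1cc(Br)cc(OC=O)c1Oc1cc(OC)cc(OC)c1
F4 | step 4 | 5-bromo-2-(3,5-dimethoxyphenoxy)-3-methoxyphenol | COc1cc(Br)cc(O)c1Oc1cc(OC)cc(OC)c1
F5 | step 7 | 5-bromo-2-fluoro-3-methoxybenzonitrile | COc1cc(Br)cc(C#N)c1F
F6 | step 7 | 5-bromo-2-[2-(3,5-dimethoxyphenoxy)-3,5-dimethoxyphenoxy]-3-methoxybenzonitrile | COc1cc(Br)cc(C#N)c1Oc1cc(OC)cc(OC)c1Oc1cc(OC)cc(OC)c1
F7 | step 7 | 1-{5-bromo-2-[2-(3,5-dimethoxyphenoxy)-3,5-dimethoxyphenoxy]-3-methoxyphenyl}methanimine | COc1cc(Br)cc(C=N)c1Oc1cc(OC)cc(OC)c1Oc1cc(OC)cc(OC)c1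
F8 | step 8 | 2-bromo-4,6-dimethoxybenzaldehyde | COc1cc(Br)c(C=O)c(OC)c1
F9 | step 10 | 2-(5-bromo-2-fluoro-3-methoxyphenyl)-1,3-dioxolane | COc1cc(Br)cc(C2OCCO2)c1F
F10 | step 10 | 2-{5-[2,4-dimethoxy-6-(2,4,6-trimethoxyphenoxy)phenoxy]-2-fluoro-3-methoxyphenyl}-1,3-dioxolane | COc1cc(Oc2c(OC)cc(OC)cc2Oc2c(OC)cc(OC)cc2OC)cc(C2OCCO2)c1F
F11 | step 10 | 5-[2,4-dimethoxy-6-(2,4,6-trimethoxyphenoxy)phenoxy]-2-fluoro-3-methoxybenzaldehyde | COc1cc(Oc2c(OC)cc(OC)cc2Oc2c(OC)cc(OC)cc2OC)cc(C=O)c1F
F12 | step 12 | undeca-O-acetate of 19 | CC(=O)Oc1cc(OC(C)=O)cc(Oc2c(OC(C)=O)cc(OC(C)=O)cc2Oc2c(OC(C)=O)cc(Oc3c(OC(C)=O)cc(OC(C)=O)cc3Oc3c(OC(C)=O)cc(OC(C)=O)cc3OC(C)=O)cc2OC(C)=O)c1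
A1 | alternative 1 | nonamethyl ether of 19 with ring A as the free resorcinol | Oc1cc(O)cc(Oc2c(OC)cc(OC)cc2Oc2c(OC)cc(Oc3c(OC)cc(OC)cc3Oc3c(OC)cc(OC)cc3OC)cc2OC)c1
A2 | alternative 1 | 4-aryloxy-6-methyl-2H-pyran-2-one carrying rings B to E as their nonamethyl ether | Cc1cc(Oc2c(OC)cc(OC)cc2Oc2c(OC)cc(Oc3c(OC)cc(OC)cc3Oc3c(OC)cc(OC)cc3OC)cc2OC)cc(=O)o1
A3 | alternative 1 | methyl (2E)-3-aryloxy-5-oxohex-2-enoate carrying rings B to E as their nonamethyl ether | COC(=O)/C=C(\CC(C)=O)Oc1c(OC)cc(OC)cc1Oc1c(OC)cc(Oc2c(OC)cc(OC)cc2Oc2c(OC)cc(OC)cc2OC)cc1OC
A4 | alternative 1 | nonamethyl tetramer phenol of rings B to E with free B1 hydroxyl | Oc1c(OC)cc(OC)cc1Oc1c(OC)cc(Oc2c(OC)cc(OC)cc2Oc2c(OC)cc(OC)cc2OC)cc1OC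
A5 | alternative 1 | triacetic acid lactone (4-hydroxy-6-methyl-2H-pyran-2-one) | Cc1cc(O)cc(=O)o1
A6 | alternative 2 | nonamethyl pentamer with ring C as a 2,6-dihydroxy-3,5-bis(methoxycarbonyl) ring | COC(=O)c1c(O)c(Oc2cc(OC)cc(OC)c2Oc2cc(OC)cc(OC)c2)c(O)c(C(=O)OC)c1Oc1c(OC)cc(OC)cc1Oc1c(OC)cc(OC)cc1OC
A7 | alternative 2 | 2-[2-(3,5-dimethoxyphenoxy)-3,5-dimethoxyphenoxy]propanedioyl dichloride | COc1cc(OC)cc(Oc2c(OC)cc(OC)cc2OC(C(=O)Cl)C(=O)Cl)c1
A8 | alternative 2 | dimethyl (2E)-3-[2,4-dimethoxy-6-(2,4,6-trimethoxyphenoxy)phenoxy]pent-2-enedioate | COC(=O)/C=C(\CC(=O)OC)Oc1c(OC)cc(OC)cc1Oc1c(OC)cc(OC)cc1OC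
A9 | alternative 3 | 2-ethoxy-6-(2,4,6-trimethoxyphenoxy)benzene-1,4-diol | CCOc1cc(O)cc(Oc2c(OC)cc(OC)cc2OC)c1O
A10 | alternative 3 | 4-(1-ethoxyethenyl)-4-hydroxy-3-(2,4,6-trimethoxyphenoxy)cyclobut-2-en-1-one (racemic) | CCOC(=C)C1(O)C(Oc2c(OC)cc(OC)cc2OC)=CC1=O
A11 | alternative 3 | 3-(2,4,6-trimethoxyphenoxy)cyclobut-3-ene-1,2-dione | O=C1C=C(Oc2c(OC)cc(OC)cc2OC)C1=O
A12 | alternative 3 | 1-ethoxyvinyllithium | [Li]C(=C)OCC
A13 | alternative 3 | (3Z)-5-ethoxy-4-hydroxy-3-(2,4,6-trimethoxyphenoxy)hexa-1,3,5-trien-1-one (dienylketene) | O=C=C/C(Oc1c(OC)cc(OC)cc1OC)=C(/O)C(=C)OCC
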